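**Plan**

- Numbering: lactone ring A is O1–C2(=O)–C3–C3a–C6a, tetrahydrofuran ring B is C3a–O4–C5–C6–C6a, and the benzylic carbon on C5 is C1'.
- Retrosynthesis cuts, in order: the C1'–O aryl ether (to (S)-pinocembrin), the lactone O1–C2 bond (C2 is the inner alkene carbon of an allyl group), then O4–C3a and C3–C3a together, and finally C5–C6 (acetate aldol).
- Enabling feature: ring B is 2,5-trans (the substituents on C3a and C5 lie on opposite faces) and C3a carries the two-carbon C3–C2 chain next to oxygen-bearing C6a. This is the pattern left when an allyl group moves from O4 to C3a in a five-membered oxonium ylide of a furan-3-one.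
- Forward order: the open chain C1'–C5–C6–C6a is built first, ring B closes in the carbenoid step, ring A follows by alkene cleavage and lactonisation, and the flavanone is joined last.
- Stereochemistry: C1' comes from methyl (R)-mandelate and is inverted to S in the final etherification; C5 from a Felkin–Anh aldol; C3a from allyl migration anti to the C5 side chain; C6a from hydride attack anti to the allyl group; the flavanone centre from (S)-pinocembrin.

Key step: step 7

Assumption: the silyl ketene acetal of methyl acetate, allyl trichloroacetimidate and (S)-pinocembrin are bought as such; the lactol is carried forward as its anomer mixture because that centre becomes the lactone carbonyl.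

**Route**

Step 1
Reactants: 1 methyl (R)-mandelate
Product: 2 methyl (R)-2-(tert-butyldimethylsilyloxy)-2-phenylacetate
Conditions: TBSCl, imidazole, DMF, rt
Reagents that add atoms: tert-butyldimethylsilyl chloride, CC(C)(C)[Si](C)(C)Cl
Why: Imidazole-promoted silyl ether formation occurs at oxygen without touching the stereocentre, and the bulky, non-chelating silyl ether later enforces Felkin–Anh control.

Step 2
Reactants: 2 methyl (R)-2-(tert-butyldimethylsilyloxy)-2-phenylacetate
Product: 3 (R)-2-(tert-butyldimethylsilyloxy)-2-phenylacetaldehyde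
Conditions: i-Bu2AlH (1.1 equiv), CH2Cl2, −78 °C; MeOH quench at −78 °C, aq. potassium sodium tartrate; crude product used at once
Reagents that add atoms: none
Why: Partial reduction of an α-silyloxy ester with i-Bu2AlH at low temperature halts at the aldehyde, and immediate use of the crude material should limit epimerisation of the α-aryl aldehyde.

Step 3
Reactants: 3 (R)-2-(tert-butyldimethylsilyloxy)-2-phenylacetaldehyde; 4 1-(tert-butyldimethylsilyloxy)-1-methoxyethene
Product: 5 methyl (3S,4R)-4-(tert-butyldimethylsilyloxy)-3-hydroxy-4-phenylbutanoate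
Conditions: BF3·OEt2 (1.1 equiv), CH2Cl2, −78 °C; aq. NaHCO3
Reagents that add atoms: compound 4, 1-(tert-butyldimethylsilyloxy)-1-methoxyethene, C=C(OC)O[Si](C)(C)C(C)(C)C
Why: A Mukaiyama aldol addition under a monodentate Lewis acid follows the polar Felkin–Anh model, the ketene acetal approaching anti to the C–OSi bond and past the hydrogen, which should set the new carbinol centre (3S) anti to the silyloxy group.

Step 4
Reactants: 5 methyl (3S,4R)-4-(tert-butyldimethylsilyloxy)-3-hydroxy-4-phenylbutanoate; 6 allyl 2,2,2-trichloroacetimidate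
Product: 7 methyl (3S,4R)-3-(allyloxy)-4-(tert-butyldimethylsilyloxy)-4-phenylbutanoate
Conditions: TfOH (cat.), cyclohexane/CH2Cl2 2:1, 0 °C → rt
Reagents that add atoms: compound 6, allyl 2,2,2-trichloroacetimidate, C=CCOC(=N)C(Cl)(Cl)Cl
Why: Acid-catalysed trichloroacetimidate alkylation allylates the hindered β-hydroxyl without base, so retro-aldol cleavage and β-elimination are avoided and the carbinol configuration is untouched.

Step 5
Reactants: 7 methyl (3S,4R)-3-(allyloxy)-4-(tert-butyldimethylsilyloxy)-4-phenylbutanoate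
Product: 8 (3S,4R)-3-(allyloxy)-4-(tert-butyldimethylsilyloxy)-4-phenylbutanoic acid
Conditions: LiOH·H2O, THF/MeOH/H2O, 0 °C → rt; 1 M HCl to pH 3
Reagents that add atoms: lithium hydroxide, [Li+].[OH-]
Why: Saponification of a methyl ester with LiOH at or below room temperature should be faster than E1cB loss of the β-allyloxy group, and the silyl ether is stable to aqueous hydroxide.

Step 6
Reactants: 8 (3S,4R)-3-(allyloxy)-4-(tert-butyldimethylsilyloxy)-4-phenylbutanoic acid
Product: 10 (4S,5R)-4-(allyloxy)-5-(tert-butyldimethylsilyloxy)-1-diazo-5-phenylpentan-2-one, via mixed carbonic anhydride 9 (not isolated)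
Conditions: i-BuOCOCl, Et3N, Et2O, −20 → 0 °C; then CH2N2 (Et2O, excess), 0 °C → rt
Reagents that add atoms: diazomethane, C=[N+]=[N-]
Why: Acylation of diazomethane by a mixed carbonic anhydride (the first stage of the Arndt–Eistert sequence) gives the α-diazoketone under neutral conditions that leave the silyl ether, the allyl ether and both stereocentres alone.

Step 7
Reactants: 10 (4S,5R)-4-(allyloxy)-5-(tert-butyldimethylsilyloxy)-1-diazo-5-phenylpentan-2-one
Product: 12 (2R,5S)-2-allyl-5-[(R)-(tert-butyldimethylsilyloxy)(phenyl)methyl]dihydrofuran-3(2H)-one, via oxonium ylide 11 (not isolated)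
Conditions: Cu(acac)2 (10 mol%), THF, reflux, slow addition of 10
Reagents that add atoms: none
Why: Cu(acac)2 extrudes N2 from 10, and the electrophilic carbon of the catalyst-bound carbenoid is attacked by a lone pair of the allyl ether oxygen, which forms the O4–C3a bond and gives oxonium ylide 11; the allyl group then moves from oxygen to the ylide carbon in a concerted suprafacial [2,3]-sigmatropic shift through a five-centre envelope transition state, forming the C3–C3a bond. The closest known reaction type is the copper-catalysed tandem oxonium ylide formation and [2,3]-rearrangement of allyloxy diazoketones to 2-allyl-tetrahydrofuran-3-ones. The one ring closes by heteroatom attack on the metal carbene carbon in a five-membered (formally 5-exo) mode, the kinetically preferred ring size for ylide formation. The new stereocentre at C2 of the furanone (R, later C3a) is controlled by the existing C5 centre: on the oxonium oxygen the allyl group sits anti to the C5 side chain and is delivered to the neighbouring carbon on that same face, so the ring should emerge 2,5-trans. The step needs chemoselectivity for ylide formation over 1,5-insertion into the benzylic C–H bond activated by the silyloxy group, over cyclopropanation and over a [1,2]-shift; this is secured by the copper acetylacetonate carbenoid, which prefers ether oxygen to C–H bonds far more than Rh2(OAc)4 does, and by the allyl group, for which the [2,3] path is much faster than a Stevens shift. The silyl ether oxygen is hindered and could only close a six-membered ylide, so it should not compete.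

Step 8
Reactants: 12 (2R,5S)-2-allyl-5-[(R)-(tert-butyldimethylsilyloxy)(phenyl)methyl]dihydrofuran-3(2H)-one
Product: 13 (2R,3R,5S)-2-allyl-5-[(R)-(tert-butyldimethylsilyloxy)(phenyl)methyl]tetrahydrofuran-3-ol
Conditions: LiBH(s-Bu)3, THF, −78 °C; aq. NH4Cl
Reagents that add atoms: none
Why: In this substrate-controlled ketone reduction the bulky trialkylborohydride should attack from the face opposite the adjacent allyl group, so the new carbinol (3R, later C6a) carries its hydroxyl cis to the allyl chain, as the lactone fusion requires.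

Step 9
Reactants: 13 (2R,3R,5S)-2-allyl-5-[(R)-(tert-butyldimethylsilyloxy)(phenyl)methyl]tetrahydrofuran-3-ol
Product: 16 (3aR,5S,6aR)-5-[(R)-(tert-butyldimethylsilyloxy)(phenyl)methyl]hexahydrofuro[3,2-b]furan-2-ol (anomer mixture), via secondary ozonide 14 (not isolated), via hydroxy aldehyde 15 (not isolated)
Conditions: O3, CH2Cl2, −78 °C; then PPh3, −78 °C → rt
Reagents that add atoms: ozone, O=[O+][O-]
Why: Ozonolysis with reductive work-up cleaves the terminal alkene to the aldehyde, which the cis hydroxyl should capture at once as the five-membered lactol; the anomeric centre is of no consequence because it becomes the lactone carbonyl.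

Step 10
Reactants: 16 (3aR,5S,6aR)-5-[(R)-(tert-butyldimethylsilyloxy)(phenyl)methyl]hexahydrofuro[3,2-b]furan-2-ol
Product: 17 (3aR,5S,6aR)-5-[(R)-(tert-butyldimethylsilyloxy)(phenyl)methyl]tetrahydrofuro[3,2-b]furan-2(3H)-one
Conditions: TEMPO (20 mol%), PhI(OAc)2 (1.5 equiv), CH2Cl2, rt
Reagents that add atoms: none
Why: Oxoammonium-mediated oxidation of a lactol to the lactone is a standard, nearly neutral transformation that tolerates the silyl ether and leaves all stereocentres alone.

Step 11
Reactants: 17 (3aR,5S,6aR)-5-[(R)-(tert-butyldimethylsilyloxy)(phenyl)methyl]tetrahydrofuro[3,2-b]furan-2(3H)-one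
Product: 18 (3aR,5S,6aR)-5-[(R)-hydroxy(phenyl)methyl]tetrahydrofuro[3,2-b]furan-2(3H)-one
Conditions: HF·pyridine, THF/pyridine, 0 °C → rt
Reagents that add atoms: none
Why: Acidic fluoride desilylation cleaves the secondary silyl ether while avoiding basic alkoxide conditions that could trigger β-elimination of O4 from the lactone, so the (R) benzylic carbinol should be released unchanged.

Step 12
Reactants: 18 (3aR,5S,6aR)-5-[(R)-hydroxy(phenyl)methyl]tetrahydrofuro[3,2-b]furan-2(3H)-one; 19 (S)-pinocembrin
Product: 21 (2S)-5-hydroxy-7-[(S)-[(3aR,5S,6aR)-2-oxohexahydrofuro[3,2-b]furan-5-yl](phenyl)methoxy]-2-phenylchroman-4-one, via alkoxyphosphonium ion 20 (not isolated)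
Conditions: PPh3, DIAD, THF, 0 °C → rt
Reagents that add atoms: compound 19, (S)-pinocembrin, Oc1cc(O)c2c(c1)O[C@H](c1ccccc1)CC2=O
Why: In this Mitsunobu etherification the alkoxyphosphonium ion 20 should be displaced with inversion by the phenoxide of 19, turning the (R) carbinol into the (S) aryl ether; the 7-hydroxyl reacts because it is the more acidic, unhindered phenol whereas the 5-hydroxyl is held in a hydrogen bond to the C4 carbonyl, and the near-neutral medium spares the base-sensitive flavanone centre.

**Compound list**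

1 | methyl (R)-mandelate | COC(=O)[C@H](O)c1ccccc1 | starting material
2 | methyl (R)-2-(tert-butyldimethylsilyloxy)-2-phenylacetate | COC(=O)[C@H](O[Si](C)(C)C(C)(C)C)c1ccccc1 | intermediate
3 | (R)-2-(tert-butyldimethylsilyloxy)-2-phenylacetaldehyde | O=C[C@H](O[Si](C)(C)C(C)(C)C)c1ccccc1 | intermediate
4 | 1-(tert-butyldimethylsilyloxy)-1-methoxyethene | C=C(OC)O[Si](C)(C)C(C)(C)C | starting material
5 | methyl (3S,4R)-4-(tert-butyldimethylsilyloxy)-3-hydroxy-4-phenylbutanoate | COC(=O)C[C@H](O)[C@H](O[Si](C)(C)C(C)(C)C)c1ccccc1 | intermediate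
6 | allyl 2,2,2-trichloroacetimidate | C=CCOC(=N)C(Cl)(Cl)Cl | starting material
7 | methyl (3S,4R)-3-(allyloxy)-4-(tert-butyldimethylsilyloxy)-4-phenylbutanoate | COC(=O)C[C@H](OCC=C)[C@H](O[Si](C)(C)C(C)(C)C)c1ccccc1 | intermediate
8 | (3S,4R)-3-(allyloxy)-4-(tert-butyldimethylsilyloxy)-4-phenylbutanoic acid | OC(=O)C[C@H](OCC=C)[C@H](O[Si](C)(C)C(C)(C)C)c1ccccc1 | intermediate
9 | (3S,4R)-3-(allyloxy)-4-(tert-butyldimethylsilyloxy)-4-phenylbutanoic isobutyl carbonic anhydride | CC(C)COC(=O)OC(=O)C[C@H](OCC=C)[C@H](O[Si](C)(C)C(C)(C)C)c1ccccc1 | intermediate (not isolated)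
10 | (4S,5R)-4-(allyloxy)-5-(tert-butyldimethylsilyloxy)-1-diazo-5-phenylpentan-2-one | C=CCO[C@@H](CC(=O)C=[N+]=[N-])[C@H](O[Si](C)(C)C(C)(C)C)c1ccccc1 | intermediate
11 | (5S)-1-allyl-5-[(R)-(tert-butyldimethylsilyloxy)(phenyl)methyl]-3-oxooxolan-1-ium-2-ide (oxonium ylide) | C=CC[O+]1[CH-]C(=O)C[C@H]1[C@H](O[Si](C)(C)C(C)(C)C)c1ccccc1 | intermediate (not isolated)
12 | (2R,5S)-2-allyl-5-[(R)-(tert-butyldimethylsilyloxy)(phenyl)methyl]dihydrofuran-3(2H)-one | C=CC[C@H]1O[C@H]([C@H](O[Si](C)(C)C(C)(C)C)c2ccccc2)CC1=O | intermediate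
13 | (2R,3R,5S)-2-allyl-5-[(R)-(tert-butyldimethylsilyloxy)(phenyl)methyl]tetrahydrofuran-3-ol | C=CC[C@H]1O[C@H]([C@H](O[Si](C)(C)C(C)(C)C)c2ccccc2)C[C@H]1O | intermediate
14 | (2R,3R,5S)-5-[(R)-(tert-butyldimethylsilyloxy)(phenyl)methyl]-2-[(1,2,4-trioxolan-3-yl)methyl]tetrahydrofuran-3-ol (secondary ozonide) | O1COOC1C[C@H]2O[C@H]([C@H](O[Si](C)(C)C(C)(C)C)c3ccccc3)C[C@H]2O | intermediate (not isolated)
15 | 2-[(2R,3R,5S)-5-[(R)-(tert-butyldimethylsilyloxy)(phenyl)methyl]-3-hydroxytetrahydrofuran-2-yl]acetaldehyde | O=CC[C@H]1O[C@H]([C@H](O[Si](C)(C)C(C)(C)C)c2ccccc2)C[C@H]1O | intermediate (not isolated)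
16 | (3aR,5S,6aR)-5-[(R)-(tert-butyldimethylsilyloxy)(phenyl)methyl]hexahydrofuro[3,2-b]furan-2-ol (anomer mixture) | OC1C[C@H]2O[C@H]([C@H](O[Si](C)(C)C(C)(C)C)c3ccccc3)C[C@H]2O1 | intermediate
17 | (3aR,5S,6aR)-5-[(R)-(tert-butyldimethylsilyloxy)(phenyl)methyl]tetrahydrofuro[3,2-b]furan-2(3H)-one | O=C1C[C@H]2O[C@H]([C@H](O[Si](C)(C)C(C)(C)C)c3ccccc3)C[C@H]2O1 | intermediate
18 | (3aR,5S,6aR)-5-[(R)-hydroxy(phenyl)methyl]tetrahydrofuro[3,2-b]furan-2(3H)-one | O=C1C[C@H]2O[C@H]([C@H](O)c3ccccc3)C[C@H]2O1 | intermediate
19 | (S)-pinocembrin, (2S)-5,7-dihydroxy-2-phenylchroman-4-one | Oc1cc(O)c2c(c1)O[C@H](c1ccccc1)CC2=O | starting material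
20 | [(R)-[(3aR,5S,6aR)-2-oxohexahydrofuro[3,2-b]furan-5-yl](phenyl)methoxy]triphenylphosphonium | O=C1C[C@H]2O[C@H]([C@H](O[P+](c3ccccc3)(c3ccccc3)c3ccccc3)c3ccccc3)C[C@H]2O1 | intermediate (not isolated)
21 | (2S)-5-hydroxy-7-[(S)-[(3aR,5S,6aR)-2-oxohexahydrofuro[3,2-b]furan-5-yl](phenyl)methoxy]-2-phenylchroman-4-one | O=C1C[C@H]2O[C@H]([C@@H](Oc3cc(O)c4c(c3)O[C@H](c3ccccc3)CC4=O)c3ccccc3)C[C@H]2O1 | target

**Summary**

Total step count: 12. Longest linear sequence: 12 steps, from 1 to 21.

Steps most likely to fail:

Step 3. The α-aryl aldehyde 3 may epimerise before or during the aldol addition, and the facial selectivity of the addition may be incomplete. The fallback avoids the aldehyde. Setting out from 2, Claisen condensation with the lithium enolate of methyl acetate (LiN(i-Pr)2, THF, −78 °C, excess enolate) should give methyl (R)-4-(tert-butyldimethylsilyloxy)-3-oxo-4-phenylbutanoate F1. Catalyst-controlled Noyori hydrogenation with RuCl2[(R)-BINAP] (H2, MeOH) should then set the 3S carbinol independently of the neighbouring centre and return to the route at 5.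

Step 7. Carbenoid insertion into the activated benzylic C–H bond or a [1,2]-shift may outrun the [2,3]-pathway, or the trans selectivity of allyl transfer may be poor. The fallback closes rings B and A together by oxycarbonylation. Setting out from 5, aminolysis with MeNHOMe·HCl and i-PrMgCl (THF, −20 °C) should give (3S,4R)-4-(tert-butyldimethylsilyloxy)-3-hydroxy-N-methoxy-N-methyl-4-phenylbutanamide F2. Addition of CH2=CHMgBr (THF, 0 °C) should give (5S,6R)-6-(tert-butyldimethylsilyloxy)-5-hydroxy-6-phenylhex-1-en-3-one F3. Narasaka–Prasad syn reduction (Et2BOMe, NaBH4, THF/MeOH, −78 °C) should give (3R,5S,6R)-6-(tert-butyldimethylsilyloxy)-6-phenylhex-1-ene-3,5-diol F4. Treatment with PdCl2 (cat.), CuCl2 and NaOAc in AcOH under CO (1 atm) should then bring about 5-exo oxypalladation by the C5 hydroxyl, CO insertion and lactonisation onto the allylic hydroxyl; the cis ring fusion fixes C3a, and the sequence comes back to the route at 17.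

Step 12. The hindered benzylic alcohol may be activated slowly, may ionise so that inversion is incomplete, or the betaine may cause side reactions at the flavanone. The fallback separates activation from displacement. Setting out from 18, MsCl and Et3N (CH2Cl2, 0 °C) should give (R)-[(3aR,5S,6aR)-2-oxohexahydrofuro[3,2-b]furan-5-yl](phenyl)methyl methanesulfonate F5 with retention. Displacement by the 7-phenoxide of 19 (K2CO3, DMF, rt) should proceed with inversion and arrive at 21.

**Further compounds**

F1 | step 3 | methyl (R)-4-(tert-butyldimethylsilyloxy)-3-oxo-4-phenylbutanoate | COC(=O)CC(=O)[C@H](O[Si](C)(C)C(C)(C)C)c1ccccc1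
F2 | step 7 | (3S,4R)-4-(tert-butyldimethylsilyloxy)-3-hydroxy-N-methoxy-N-methyl-4-phenylbutanamide | CON(C)C(=O)C[C@H](O)[C@H](O[Si](C)(C)C(C)(C)C)c1ccccc1
F3 | step 7 | (5S,6R)-6-(tert-butyldimethylsilyloxy)-5-hydroxy-6-phenylhex-1-en-3-one | C=CC(=O)C[C@H](O)[C@H](O[Si](C)(C)C(C)(C)C)c1ccccc1
F4 | step 7 | (3R,5S,6R)-6-(tert-butyldimethylsilyloxy)-6-phenylhex-1-ene-3,5-diol | C=C[C@H](O)C[C@H](O)[C@H](O[Si](C)(C)C(C)(C)C)c1ccccc1
F5 | step 12 | (R)-[(3aR,5S,6aR)-2-oxohexahydrofuro[3,2-b]furan-5-yl](phenyl)methyl methanesulfonate | O=C1C[C@H]2O[C@H]([C@H](OS(C)(=O)=O)c3ccccc3)C[C@H]2O1
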